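**Plan**

1. The target is a 2,5-diaryl-3,4-bis(hydroxymethyl)oxolane (ring O1, C2–C5) with 2,3-cis, 3,4-trans, 4,5-cis substituents. The retrosynthesis first cuts the C5–aryl bond (aryl nucleophile onto a C5 oxocarbenium ion), then cuts O1–C5 and C3–C4 together, which opens the only ring.
2. Enabling feature: O1–C2(aryl)–C3 is an aldol (β-hydroxy ester) unit, a 1,3-O,C-dinucleophile as its dianion. C4(CH2OH)–C5 has the skeleton and oxygenation of glyceric acid (serine), a 1,2-dielectrophile as its α-triflyloxy ester. Their union gives the oxolane ring as a γ-lactone in one operation.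
3. Forward order: aryl β-keto ester → (S)-β-hydroxy ester; O-benzyl-D-serine → α-triflyloxy ester; dianion alkylation/lactonisation (ring formed); lactone → lactol → sulfone → arylzinc addition at C5; ester reduction; debenzylation.
4. Stereochemistry: C2 by asymmetric transfer hydrogenation; C3 by 1,2-induction in the chelated dianion (anti alkylation, which is 2,3-cis in the ring); C4 from D-serine with SN2 inversion (3,4-trans); C5 by face-selective aryl addition to the oxocarbenium ion (4,5-cis).

Key step: step 6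

Assumption: the SMILES is read as the (2S,3S,4S,5S) isomer (each aryl group cis to the neighbouring CH2OH group, the two CH2OH groups trans), and compounds 1, 2, 6 and 15 are taken as commercial.

**Route**

Step 1
Reactants: 1 methyl 4-(benzyloxy)-3-methoxybenzoate; 2 tert-butyl acetate
Product: 4 tert-butyl 3-[4-(benzyloxy)-3-methoxyphenyl]-3-oxopropanoate, via lithium enolate of tert-butyl acetate 3 (not isolated)
Conditions: LiN(iPr)2 (2.2 equiv), 2 (2.1 equiv), THF, −78 °C; then 1, −78 → 0 °C; AcOH
Reagents that add atoms: none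
Why: Crossed Claisen condensation in which the ester enolate acylates the non-enolisable aryl ester and deprotonation of the β-keto ester by the second equivalent of enolate drives the reaction; no stereocentre is formed.

Step 2
Reactants: 4 tert-butyl 3-[4-(benzyloxy)-3-methoxyphenyl]-3-oxopropanoate
Product: 5 tert-butyl (3S)-3-[4-(benzyloxy)-3-methoxyphenyl]-3-hydroxypropanoate
Conditions: RuCl[(S,S)-TsDPEN](p-cymene) (1 mol %), HCO2H/Et3N (5:2), 40 °C
Reagents that add atoms: none
Why: Noyori–Ikariya asymmetric transfer hydrogenation of an aryl ketone, in which the (S,S)-catalyst should deliver hydride to the face that gives the (S)-carbinol (the sense known for aryl alkyl ketones), setting C2 of the target while benzyl ethers and the tert-butyl ester stay untouched.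

Step 3
Reactants: 6 O-benzyl-D-serine
Product: 7 (2R)-3-(benzyloxy)-2-hydroxypropanoic acid
Conditions: NaNO2, 1 M aq. H2SO4, 0 °C → rt
Reagents that add atoms: water, O
Why: Diazotisation of an α-amino acid with neighbouring carboxylate participation (double inversion) replaces NH2 by OH with net retention, so the (R)-centre of D-serine is carried over.

Step 4
Reactants: 7 (2R)-3-(benzyloxy)-2-hydroxypropanoic acid
Product: 8 methyl (2R)-3-(benzyloxy)-2-hydroxypropanoate
Conditions: MeOH, H2SO4 (cat.), 50 °C
Reagents that add atoms: methanol, CO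
Why: Fischer esterification, which does not touch the stereocentre.

Step 5
Reactants: 8 methyl (2R)-3-(benzyloxy)-2-hydroxypropanoate
Product: 9 methyl (2R)-3-(benzyloxy)-2-[(trifluoromethanesulfonyl)oxy]propanoate
Conditions: Tf2O, 2,6-lutidine, CH2Cl2, −78 °C; used at once
Reagents that add atoms: trifluoromethanesulfonic anhydride, O=S(=O)(OS(=O)(=O)C(F)(F)F)C(F)(F)F
Why: O-sulfonylation with retention (the C–O bond is not broken) turns the secondary alcohol into a leaving group reactive enough for SN2 at −78 °C, and the hindered base should avoid elimination.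

Step 6
Reactants: 5 tert-butyl (3S)-3-[4-(benzyloxy)-3-methoxyphenyl]-3-hydroxypropanoate; 9 methyl (2R)-3-(benzyloxy)-2-[(trifluoromethanesulfonyl)oxy]propanoate
Product: 12 tert-butyl (2S,3R,4S)-2-[4-(benzyloxy)-3-methoxyphenyl]-4-[(benzyloxy)methyl]-5-oxooxolane-3-carboxylate, via dilithium alkoxide enolate 10 (not isolated), via open-chain lithium alkoxide 11 (not isolated)
Conditions: LiN(iPr)2 (2.2 equiv), THF, −78 → −20 °C; 9 (1.2 equiv), −78 → −20 °C; AcOH, → rt
Reagents that add atoms: none
Why: Proposed new method: the chelated dilithium dianion 10 should attack the α-triflyloxy ester 9 by SN2 at carbon (C3–C4 bond), and the lithium alkoxide 11 so formed should close the ring by addition–elimination at the methyl ester (O1–C5 bond); the closest known reaction types are the anti-selective Fráter–Seebach alkylation with primary halides and the invertive alkylation of stabilised enolates with secondary α-triflyloxy esters, which have not been combined on a β-oxido ester enolate. The oxolanone ring closes in a 5-exo-trig mode (alkoxide oxygen onto the ester C=O, methoxide leaving). The new C3 centre is set by 1,2-induction: in the six-membered lithium chelate the electrophile approaches anti to the aryl group on the carbinol carbon, giving the anti aldol-type relationship that is 2,3-cis (aryl/ester) in the ring. The new C4 centre is set by inversion at the D-serine-derived triflate carbon, which places CH2OBn trans to the C3 ester. The step needs C- over O-alkylation, substitution over elimination or acyl attack, and lactonisation onto the methyl and not the tert-butyl ester; the soft enolate carbon and the triflate leaving group at −78 °C should secure the first two, and ring size (five- against four-membered) the third.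

Step 7
Reactants: 12 tert-butyl (2S,3R,4S)-2-[4-(benzyloxy)-3-methoxyphenyl]-4-[(benzyloxy)methyl]-5-oxooxolane-3-carboxylate
Product: 13 tert-butyl (2S,3R,4S)-2-[4-(benzyloxy)-3-methoxyphenyl]-4-[(benzyloxy)methyl]-5-hydroxyoxolane-3-carboxylate (both anomers)
Conditions: iBu2AlH (1.2 equiv), toluene, −78 °C; aq. potassium sodium tartrate
Reagents that add atoms: none
Why: Partial reduction of a γ-lactone stops at the aluminium hemiacetal at −78 °C while the hindered tert-butyl ester should react far more slowly; the new C5 centre is an anomeric mixture that converges in step 9.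

Step 8
Reactants: 13 tert-butyl (2S,3R,4S)-2-[4-(benzyloxy)-3-methoxyphenyl]-4-[(benzyloxy)methyl]-5-hydroxyoxolane-3-carboxylate
Product: 14 tert-butyl (2S,3R,4S)-5-(benzenesulfonyl)-2-[4-(benzyloxy)-3-methoxyphenyl]-4-[(benzyloxy)methyl]oxolane-3-carboxylate (both C5 epimers)
Conditions: PhSO2H, CaCl2, CH2Cl2, rt
Reagents that add atoms: benzenesulfinic acid, O=S(O)c1ccccc1
Why: Acid-mediated exchange of the lactol hydroxyl for benzenesulfinate through the oxocarbenium ion (anomeric sulfone formation), driven by the desiccant; C5 is again not controlled at this stage.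

Step 9
Reactants: 14 tert-butyl (2S,3R,4S)-5-(benzenesulfonyl)-2-[4-(benzyloxy)-3-methoxyphenyl]-4-[(benzyloxy)methyl]oxolane-3-carboxylate; 15 1-(benzyloxy)-4-bromo-2-methoxybenzene
Product: 18 tert-butyl (2S,3R,4S,5S)-2,5-bis[4-(benzyloxy)-3-methoxyphenyl]-4-[(benzyloxy)methyl]oxolane-3-carboxylate, via arylmagnesium bromide 16 (not isolated), via arylzinc bromide 17 (not isolated)
Conditions: 15, Mg, THF, 50 °C; ZnBr2, THF, 0 °C → rt; then 14, rt
Reagents that add atoms: none
Why: Substitution of a 2-sulfonyl cyclic ether by an arylzinc reagent: ZnBr2 ionises the sulfone to the oxocarbenium ion, and the aryl group should add by inside attack on the envelope with the C3 and C4 substituents pseudo-equatorial, that is cis to the C4 CH2OBn group and anti to the C3 ester and C2 aryl group, which sets C5 as (S) (4,5-cis, aryl groups trans), the course known for 3,4-dialkyl-5-aryl analogues.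

Step 10
Reactants: 18 tert-butyl (2S,3R,4S,5S)-2,5-bis[4-(benzyloxy)-3-methoxyphenyl]-4-[(benzyloxy)methyl]oxolane-3-carboxylate
Product: 19 [(2S,3S,4S,5S)-2,5-bis[4-(benzyloxy)-3-methoxyphenyl]-4-[(benzyloxy)methyl]oxolan-3-yl]methanol
Conditions: LiAlH4, THF, 0 °C → rt
Reagents that add atoms: none
Why: Hydride reduction of the ester to the primary alcohol, in which carbonyl addition should be faster than α-deprotonation so that C3 keeps its configuration.

Step 11
Reactants: 19 [(2S,3S,4S,5S)-2,5-bis[4-(benzyloxy)-3-methoxyphenyl]-4-[(benzyloxy)methyl]oxolan-3-yl]methanol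
Product: 20 eduesmine, [(2S,3S,4S,5S)-2,5-bis(4-hydroxy-3-methoxyphenyl)oxolane-3,4-diyl]dimethanol
Conditions: H2 (1 atm), Pd/C (10%), EtOAc/MeOH, rt
Reagents that add atoms: none
Why: Hydrogenolysis of the two aryl benzyl ethers and the alkyl benzyl ether under neutral conditions at 1 atm, under which the ring C–O bonds of 2,5-diaryloxolanes are normally kept, and no stereocentre is touched.

**Compound list**

1 | methyl 4-(benzyloxy)-3-methoxybenzoate | COC(=O)c1ccc(OCc2ccccc2)c(OC)c1 | starting material
2 | tert-butyl acetate | CC(=O)OC(C)(C)C | starting material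
3 | lithium enolate of tert-butyl acetate | [Li+].[O-]C(=C)OC(C)(C)C | intermediate (not isolated)
4 | tert-butyl 3-[4-(benzyloxy)-3-methoxyphenyl]-3-oxopropanoate | COc1cc(C(=O)CC(=O)OC(C)(C)C)ccc1OCc1ccccc1 | intermediate
5 | tert-butyl (3S)-3-[4-(benzyloxy)-3-methoxyphenyl]-3-hydroxypropanoate | O[C@H](c1ccc(OCc2ccccc2)c(OC)c1)CC(=O)OC(C)(C)C | intermediate
6 | O-benzyl-D-serine, (2R)-2-amino-3-(benzyloxy)propanoic acid | N[C@H](COCc1ccccc1)C(=O)O | starting material
7 | (2R)-3-(benzyloxy)-2-hydroxypropanoic acid | O[C@H](COCc1ccccc1)C(=O)O | intermediate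
8 | methyl (2R)-3-(benzyloxy)-2-hydroxypropanoate | O[C@H](COCc1ccccc1)C(=O)OC | intermediate
9 | methyl (2R)-3-(benzyloxy)-2-[(trifluoromethanesulfonyl)oxy]propanoate | O=S(=O)(O[C@H](COCc1ccccc1)C(=O)OC)C(F)(F)F | intermediate
10 | dilithium alkoxide enolate of 5 | [Li+].[Li+].[O-][C@H](c1ccc(OCc2ccccc2)c(OC)c1)C=C([O-])OC(C)(C)C | intermediate (not isolated)
11 | lithium alkoxide of 1-tert-butyl 4-methyl (2R,3S)-2-[(S)-[4-(benzyloxy)-3-methoxyphenyl](hydroxy)methyl]-3-[(benzyloxy)methyl]butanedioate | [Li+].[O-][C@H](c1ccc(OCc2ccccc2)c(OC)c1)[C@H](C(=O)OC(C)(C)C)[C@H](C(=O)OC)COCc1ccccc1 | intermediate (not isolated)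
12 | tert-butyl (2S,3R,4S)-2-[4-(benzyloxy)-3-methoxyphenyl]-4-[(benzyloxy)methyl]-5-oxooxolane-3-carboxylate | O=C1O[C@H](c2ccc(OCc3ccccc3)c(OC)c2)[C@H](C(=O)OC(C)(C)C)[C@H]1COCc1ccccc1 | intermediate
13 | tert-butyl (2S,3R,4S)-2-[4-(benzyloxy)-3-methoxyphenyl]-4-[(benzyloxy)methyl]-5-hydroxyoxolane-3-carboxylate (both anomers) | OC1O[C@H](c2ccc(OCc3ccccc3)c(OC)c2)[C@H](C(=O)OC(C)(C)C)[C@H]1COCc1ccccc1 | intermediate
14 | tert-butyl (2S,3R,4S)-5-(benzenesulfonyl)-2-[4-(benzyloxy)-3-methoxyphenyl]-4-[(benzyloxy)methyl]oxolane-3-carboxylate (both C5 epimers) | O=S(=O)(c1ccccc1)C1O[C@H](c2ccc(OCc3ccccc3)c(OC)c2)[C@H](C(=O)OC(C)(C)C)[C@H]1COCc1ccccc1 | intermediate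
15 | 1-(benzyloxy)-4-bromo-2-methoxybenzene | COc1cc(Br)ccc1OCc1ccccc1 | starting material
16 | [4-(benzyloxy)-3-methoxyphenyl]magnesium bromide | COc1cc([Mg]Br)ccc1OCc1ccccc1 | intermediate (not isolated)
17 | [4-(benzyloxy)-3-methoxyphenyl]zinc bromide | COc1cc([Zn]Br)ccc1OCc1ccccc1 | intermediate (not isolated)
18 | tert-butyl (2S,3R,4S,5S)-2,5-bis[4-(benzyloxy)-3-methoxyphenyl]-4-[(benzyloxy)methyl]oxolane-3-carboxylate | COc1cc([C@H]2O[C@H](c3ccc(OCc4ccccc4)c(OC)c3)[C@H](C(=O)OC(C)(C)C)[C@H]2COCc2ccccc2)ccc1OCc1ccccc1 | intermediate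
19 | [(2S,3S,4S,5S)-2,5-bis[4-(benzyloxy)-3-methoxyphenyl]-4-[(benzyloxy)methyl]oxolan-3-yl]methanol | COc1cc([C@H]2O[C@H](c3ccc(OCc4ccccc4)c(OC)c3)[C@H](CO)[C@H]2COCc2ccccc2)ccc1OCc1ccccc1 | intermediate
20 | eduesmine, [(2S,3S,4S,5S)-2,5-bis(4-hydroxy-3-methoxyphenyl)oxolane-3,4-diyl]dimethanol | COc1cc([C@H]2O[C@H](c3ccc(O)c(OC)c3)[C@H](CO)[C@H]2CO)ccc1O | target

**Count and risks**

Total step count: 11. Longest linear sequence: 9 steps (6 → 20, steps 3 to 11).

Steps most likely to fail:

Step 6 (proposed new method). The strongly basic dianion may take the acidic α-proton of triflate 9 and trigger β-elimination, may attack the ester carbonyl or sulfur instead of carbon, or may lose its facial preference in a mismatched pairing, so that the C3–C4 bond does not form cleanly. The fallback uses known chemistry only, sets out from 5 and comes back at 12. Fráter–Seebach alkylation of the same dianion with allyl bromide (LiN(iPr)2, THF, −78 → −20 °C) should give the anti product tert-butyl (2R)-2-[(S)-[4-(benzyloxy)-3-methoxyphenyl](hydroxy)methyl]pent-4-enoate F1. Lemieux–Johnson cleavage of the terminal alkene (K2OsO4·2H2O cat., NaIO4, 2,6-lutidine, dioxane/H2O) should give the lactol tert-butyl (2S,3R)-2-[4-(benzyloxy)-3-methoxyphenyl]-5-hydroxyoxolane-3-carboxylate F2. Oxidation (TEMPO cat., PhI(OAc)2, CH2Cl2) should give the lactone tert-butyl (2S,3R)-2-[4-(benzyloxy)-3-methoxyphenyl]-5-oxooxolane-3-carboxylate F3. Its lithium enolate (LiN(SiMe3)2, THF, −78 °C) is alkylated with benzyl chloromethyl ether anti to the C3 ester, which should give 12. Compounds 6 to 9 are then not needed.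

Step 9. The oxocarbenium ion may be captured with insufficient facial discrimination (C4 carries CH2OBn and C3 an ester in place of the alkyl groups of the precedent), or the cation may be trapped by the C3 ester carbonyl. The fallback sets out from 12 and comes back at 19; it sets C4 and C5 by syn delivery of hydrogen instead of by nucleophile capture. Bromide 15 is lithiated (n-BuLi, THF, −78 °C) to [4-(benzyloxy)-3-methoxyphenyl]lithium F4, which should add to lactone 12 to give the hemiketal tert-butyl (2S,3R,4S)-2,5-bis[4-(benzyloxy)-3-methoxyphenyl]-4-[(benzyloxy)methyl]-5-hydroxyoxolane-3-carboxylate F5. Dehydration (pyridinium p-toluenesulfonate, toluene, 4 Å molecular sieves) should give tert-butyl (2S,3R)-2,5-bis[4-(benzyloxy)-3-methoxyphenyl]-4-[(benzyloxy)methyl]-2,3-dihydrofuran-3-carboxylate F6. LiAlH4 should reduce the ester to the homoallylic alcohol [(2S,3S)-2,5-bis[4-(benzyloxy)-3-methoxyphenyl]-4-[(benzyloxy)methyl]-2,3-dihydrofuran-3-yl]methanol F7. Hydroxyl-directed hydrogenation ([Ir(cod)(PCy3)(py)]PF6, H2, CH2Cl2) should add both hydrogen atoms on the face of the C3 CH2OH group, so that the C4 CH2OBn group and the C5 aryl group end up on the opposite face, which is 19.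

Step 2. Hydride transfer to the electron-rich aryl ketone may be slow and the enantioface discrimination incomplete; the minor enantiomer of 5 would then run through step 6 as a diastereomeric series. The fallback sets out from 4 and comes back at 5. NaBH4 (MeOH, 0 °C) should give racemic tert-butyl 3-[4-(benzyloxy)-3-methoxyphenyl]-3-hydroxypropanoate F8. Kinetic resolution by lipase-catalysed acetylation (Burkholderia cepacia lipase, vinyl acetate, iPr2O, 30 °C) is expected, by the empirical rule for secondary carbinols with the aryl group as the large substituent, to acetylate the (R)-enantiomer to tert-butyl (3R)-3-(acetyloxy)-3-[4-(benzyloxy)-3-methoxyphenyl]propanoate F9 and to leave (S)-alcohol 5, which is separated by chromatography.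

**Further compounds**

F1 | step 6 | tert-butyl (2R)-2-[(S)-[4-(benzyloxy)-3-methoxyphenyl](hydroxy)methyl]pent-4-enoate | O[C@H](c1ccc(OCc2ccccc2)c(OC)c1)[C@H](C(=O)OC(C)(C)C)CC=C
F2 | step 6 | tert-butyl (2S,3R)-2-[4-(benzyloxy)-3-methoxyphenyl]-5-hydroxyoxolane-3-carboxylate (both anomers) | OC1O[C@H](c2ccc(OCc3ccccc3)c(OC)c2)[C@H](C(=O)OC(C)(C)C)C1
F3 | step 6 | tert-butyl (2S,3R)-2-[4-(benzyloxy)-3-methoxyphenyl]-5-oxooxolane-3-carboxylate | O=C1O[C@H](c2ccc(OCc3ccccc3)c(OC)c2)[C@H](C(=O)OC(C)(C)C)C1
F4 | step 9 | [4-(benzyloxy)-3-methoxyphenyl]lithium | COc1cc([Li])ccc1OCc1ccccc1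
F5 | step 9 | tert-butyl (2S,3R,4S)-2,5-bis[4-(benzyloxy)-3-methoxyphenyl]-4-[(benzyloxy)methyl]-5-hydroxyoxolane-3-carboxylate (both anomers) | COc1cc(C2(O)O[C@H](c3ccc(OCc4ccccc4)c(OC)c3)[C@H](C(=O)OC(C)(C)C)[C@H]2COCc2ccccc2)ccc1OCc1ccccc1
F6 | step 9 | tert-butyl (2S,3R)-2,5-bis[4-(benzyloxy)-3-methoxyphenyl]-4-[(benzyloxy)methyl]-2,3-dihydrofuran-3-carboxylate | COc1cc(C2=C(COCc3ccccc3)[C@@H](C(=O)OC(C)(C)C)[C@@H](c3ccc(OCc4ccccc4)c(OC)c3)O2)ccc1OCc1ccccc1
F7 | step 9 | [(2S,3S)-2,5-bis[4-(benzyloxy)-3-methoxyphenyl]-4-[(benzyloxy)methyl]-2,3-dihydrofuran-3-yl]methanol | COc1cc(C2=C(COCc3ccccc3)[C@@H](CO)[C@@H](c3ccc(OCc4ccccc4)c(OC)c3)O2)ccc1OCc1ccccc1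
F8 | step 2 | tert-butyl 3-[4-(benzyloxy)-3-methoxyphenyl]-3-hydroxypropanoate (racemic) | OC(c1ccc(OCc2ccccc2)c(OC)c1)CC(=O)OC(C)(C)C
F9 | step 2 | tert-butyl (3R)-3-(acetyloxy)-3-[4-(benzyloxy)-3-methoxyphenyl]propanoate | CC(=O)O[C@@H](c1ccc(OCc2ccccc2)c(OC)c1)CC(=O)OC(C)(C)C
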